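1. Numbering (daucane): C1 is the quaternary ring-fusion carbon with methyl C15. C2 and C3 are the CH2 groups of the five-membered ring. C4 is the carbinol carbon with the isopropyl group (C11–C13), C5 the ring-fusion CH, C6 the acyloxy carbon, C7 a CH2, C8 the carbon with methylene C14, C9 the free carbinol and C10 a CH2. On is the oxygen on Cn; β is the face of C15 and α the other face.
2. Enabling feature: six consecutive atoms of the seven-membered ring, C5 to C10, bear O6, O9 and the one-carbon branch C14 at C8, just as a para-dioxygenated toluene does. The seventh atom, C1, is shared with the five-membered ring and is bonded to both C5 and C10.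
3. Retrosynthetic cuts in order: acyl–O6; C1–C5 together with C1–C10 (a carbene taken out of an arene bond, which restores the benzene ring and opens the five-membered ring); C1–C2 (diazoethane plus acid chloride); C3–C4 (allylation of an aryl ketone); C4–C5 (Friedel–Crafts acylation).
4. Forward: the benzene ring is bought and a temporary six-membered O4–Si–O6 ring is added. One step then closes the five-membered ring and widens the benzene ring to the seven-membered ring. C2 is deoxygenated and the two enol ethers are unmasked in turn: C6 first (used to move the C7=C8 bond out to C8=C14), C9 last.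
5. Stereochemistry: C4 by reagent control (chiral allylsilane); C1 relayed from C4 through the silicon tether; C5 by equilibrating protonation (trans fusion); C6 by hydride delivery from the C4 hydroxyl; C9 by α-face hydride addition and Mitsunobu inversion.

Key step: step 7

Assumption: the (S,S) enantiomer of silane 5 is taken to be the one that attacks the Si face of ketone 4. If the sense of induction is the opposite, its commercially available mirror image is used and nothing else changes.

Step 1
Reactants: 1 2,5-dimethoxytoluene; 2 isobutyryl chloride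
Product: 4 hydroxy ketone 1-(2-hydroxy-5-methoxy-4-methylphenyl)-2-methylpropan-1-one, via dimethoxy ketone 3 (not isolated)
Conditions: AlCl3 (2.5 equiv), CH2Cl2, 0 °C to reflux; ice, 1 M HCl
Reagents that add atoms: none
Why: Friedel–Crafts acylation should occur para to the methyl group and ortho to a methoxy group, the most activated and least crowded position of 1, and excess AlCl3 chelated between the new carbonyl and the neighbouring methoxy oxygen then cleaves only that ether (chelation-directed demethylation), which frees the future O6.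

Step 2
Reactants: 4 hydroxy ketone; 5 (3aS,7aS)-2-allyl-1,3-bis(4-bromobenzyl)-2-chlorooctahydro-1H-benzo[d][1,3,2]diazasilole
Product: 8 (R)-2-(3-hydroxy-2-methylhex-5-en-3-yl)-4-methoxy-5-methylphenol, via aryloxysilane 6 (not isolated), via spirocyclic allyl-transfer adduct 7 (not isolated)
Conditions: CH2Cl2, 23 to 40 °C; then 1 M aq citric acid, EtOAc
Reagents that add atoms: none
Why: In this phenol-directed asymmetric allylation of a ketone by a strained chiral allylchlorosilane, a reaction type established for hindered 2-hydroxyaryl ketones, the phenol displaces chloride, the ketone oxygen binds the Lewis-acidic silicon and allyl is transferred within a closed array, so the diamine backbone should steer it to the Si face and set C4 as R.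

Step 3
Reactants: 8 phenol carbinol
Product: 9 (4R)-4-allyl-2,2-di-tert-butyl-4-isopropyl-6-methoxy-7-methyl-4H-benzo[d][1,3,2]dioxasiline
Conditions: tBu2Si(OTf)2 (1.2 equiv), 2,6-lutidine (3 equiv), CH2Cl2, 0 to 40 °C
Reagents that add atoms: di-tert-butylsilyl bis(trifluoromethanesulfonate), CC(C)(C)[Si](OS(=O)(=O)C(F)(F)F)(OS(=O)(=O)C(F)(F)F)C(C)(C)C
Why: Silylene protection with the bis(triflate), which is known to engage even tertiary alcohols, should start at the phenol and close intramolecularly on the tertiary hydroxyl, while 2,6-lutidine keeps the medium non-acidic so that the benzylic carbinol does not ionise.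

Step 4
Reactants: 9 allyl silylene
Product: 11 2-[(4R)-2,2-di-tert-butyl-4-isopropyl-6-methoxy-7-methyl-4H-benzo[d][1,3,2]dioxasilin-4-yl]acetaldehyde, via vicinal diol 10 (not isolated)
Conditions: OsO4 (2 mol %), NaIO4 (4 equiv), 2,6-lutidine (2 equiv), dioxane/H2O 3:1, 23 °C
Reagents that add atoms: osmium tetroxide, O=[Os](=O)(=O)=O; sodium periodate, [Na+].[O-]I(=O)(=O)=O
Why: In this Lemieux–Johnson cleavage the catalytic dihydroxylation finds only one alkene, periodate cleaves diol 10 in situ, and the lutidine buffer spares the silylene and the electron-rich ring.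

Step 5
Reactants: 11 aldehyde
Product: 12 2-[(4R)-2,2-di-tert-butyl-4-isopropyl-6-methoxy-7-methyl-4H-benzo[d][1,3,2]dioxasilin-4-yl]acetic acid
Conditions: NaClO2, NaH2PO4, 2-methylbut-2-ene (20 equiv), tBuOH/H2O, 0 to 23 °C
Reagents that add atoms: sodium chlorite, [Na+].[O-]Cl=O
Why: Pinnick oxidation is selective for the aldehyde, the phosphate buffer is mild enough for the aryl–O–Si linkage, and the alkene scavenger removes HOCl before it can chlorinate the ring.

Step 6
Reactants: 12 acid; 13 N-ethyl-N-nitrosourea
Product: 16 3-diazo-1-[(4R)-2,2-di-tert-butyl-4-isopropyl-6-methoxy-7-methyl-4H-benzo[d][1,3,2]dioxasilin-4-yl]butan-2-one, via acid chloride 14 (not isolated), via diazoethane 15 (not isolated)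
Conditions: 12, Me2C=C(Cl)NMe2, CH2Cl2, 0 °C; in a second flask 13, 40% aq KOH, Et2O, 0 °C, ether layer decanted and dried over KOH; 14 added to 15 (4 equiv), Et2O, −20 to 0 °C
Reagents that add atoms: 1-chloro-N,N,2-trimethylprop-1-en-1-amine, CC(C)=C(Cl)N(C)C (chlorine of 14 only)
Why: This is the acylation of a diazoalkane by an acid chloride (first stage of the Arndt–Eistert sequence), in which the chloroenamine makes 14 under neutral conditions that the silylene tolerates and excess diazoethane both attacks the acyl chloride at carbon and consumes the HCl, giving the 2-diazo ketone that carries C1 and C15.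

Step 7
Reactants: 16 tethered 2-diazo ketone
Product: 18 silylene-bridged 8a-methylazulenone (1R,4R)-4,6-(di-tert-butylsilanediyldioxy)-9-methoxydauca-5,7,9-trien-2-one, via norcaradiene 17 (not isolated)
Conditions: Rh2(OAc)4 (1 mol %), CH2Cl2, reflux, slow addition of 16 at high dilution; filtration through Et3N-deactivated silica
Reagents that add atoms: none
Why: Rh2(OAc)4 expels N2 from 16 and the electrophilic keto carbenoid at C1 adds across the C5–C10 bond of the electron-rich ring to give norcaradiene 17, whose disrotatory six-electron ring opening cleaves C5–C10 and leaves cycloheptatriene 18 with C6 and C9 as enol ethers. The closest known reaction type is the intramolecular Buchner reaction of 2-diazo-5-arylpentan-3-ones with Rh2(OAc)4, which gives 8a-methylazulenones and places a benzylic substituent trans to the new methyl group. The five-membered ring closes in a 5-exo sense, C1 reaching the ipso carbon C5 through the three-atom link C2–C3–C4, whereas the seven-membered ring is not closed end to end but arises by one-carbon expansion of the benzene ring when the cyclopropane bond shared with it breaks. C1, the only new stereocentre, is controlled by C4 through the O4–Si–O6 ring, which keeps O4 near the arene plane on the C6 side, so that C3 and the isopropyl group stand on opposite faces, the carbenoid can reach only the face that carries C3, and C15 must end up cis to O4 and trans to the isopropyl group. The regioselectivity needed, C5–C10 instead of C5–C6, is secured by the same geometry, which leans C3 towards C10, and by the silyloxy group that crowds C6. The chemoselectivity needed, arene addition ahead of 1,2-hydride shift from C15, insertion into the isopropyl methine C–H and ylide formation at O4, rests on the nucleophilic, closely held ring and on the crowded, weakly basic siloxane oxygen, and the methyl group on C1 bars later aromatisation of 18 to a tetralone.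

Step 8
Reactants: 18 azulenone
Product: 19 (1R,2S,4R)-4,6-(di-tert-butylsilanediyldioxy)-9-methoxydauca-5,7,9-trien-2-ol
Conditions: iBu2AlH (1.2 equiv), CH2Cl2, −78 °C; aq potassium sodium tartrate
Reagents that add atoms: none
Why: Low-temperature, base-free hydride reduction of the cyclopentanone removes at once the carbonyl that makes O4 a β-leaving group, and attack should come from the β face because the pseudo-axial isopropyl group covers the α face, giving the 2α-alcohol, whose configuration is of no consequence.

Step 9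
Reactants: 19 alcohol
Product: 20 O-[(1R,2S,4R)-4,6-(di-tert-butylsilanediyldioxy)-9-methoxydauca-5,7,9-trien-2-yl] 1H-imidazole-1-carbothioate
Conditions: 1,1'-thiocarbonyldiimidazole (3 equiv), DMAP (0.2 equiv), toluene, 90 °C
Reagents that add atoms: 1,1'-thiocarbonyldiimidazole, S=C(n1ccnc1)n1ccnc1
Why: Thioacyl transfer under DMAP catalysis, the first half of the Barton–McCombie sequence, is the standard neutral activation of hindered secondary alcohols and leaves both enol ethers untouched.

Step 10
Reactants: 20 thiocarbonylimidazolide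
Product: 21 (1R,4R)-4,6-(di-tert-butylsilanediyldioxy)-9-methoxydauca-5,7,9-triene
Conditions: Bu3SnH (2 equiv), AIBN (0.2 equiv), toluene, 90 °C
Reagents that add atoms: none
Why: In this Barton–McCombie deoxygenation the C2 radical should be quenched by Bu3SnH before it can rearrange, since the C1–C2 bond lies close to the nodal planes of the C5=C6 and C9=C10 π bonds and three-membered ring closure onto them is geometrically disfavoured.

Step 11
Reactants: 21 triene
Product: 23 (1R,4R,5R)-4-hydroxy-9-methoxydauca-7,9-dien-6-one, via trienol 22 (not isolated)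
Conditions: Bu4NF (2.5 equiv), AcOH (2.5 equiv), THF, 0 to 40 °C
Reagents that add atoms: none
Why: Fluoride-induced desilylation cleaves both Si–O bonds in a buffered, nearly neutral medium, so the C6 enol ether is unmasked without the acid that would expel the allylic O4, trienol 22 ketonises by protonation at C5, and reversible enolisation in the acetate buffer should settle on the trans-fused 5αH epimer, in which C6 is anti to the isopropyl group and the C4 hydroxyl is hydrogen-bonded to the ketone.

Step 12
Reactants: 23 β-hydroxy dienone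
Product: 26 (1R,4R,5S,6S)-9-methoxydauca-8(14),9-diene-4,6-diol, via dilithium trienolate 24 (not isolated), via deconjugated enone 25 (not isolated)
Conditions: LiN(iPr)2 (2.4 equiv), THF, −78 to −40 °C; AcOH (10 equiv), THF, −78 °C; then Me4NBH(OAc)3 (6 equiv), MeCN/AcOH, −40 to −20 °C; aq potassium sodium tartrate
Reagents that add atoms: lithium diisopropylamide, [Li+].CC(C)[N-]C(C)C (lithium of 24 only)
Why: Deconjugative kinetic protonation of an extended enolate is followed in the same flask by Evans–Saksena reduction, because C14 carries the only γ-hydrogens of 23 (C9 is still an sp2 enol-ether carbon) and C5–H is shielded by two quaternary neighbours, so the amide base should give 24, acetic acid protonates it at the α-carbon C7, and the borohydride bound to the β-oriented C4 hydroxyl then delivers hydride to the β face of C6 to give the 6α-alcohol (6S, anti to O4) before 25 can reconjugate.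

Step 13
Reactants: 27 4-hydroxybenzoic acid
Product: 29 4-(tert-butyldimethylsilyloxy)benzoic acid, via bis-silyl derivative 28 (not isolated)
Conditions: TBSCl (2.3 equiv), imidazole (5 equiv), DMF, 23 °C; then AcOH/THF/H2O, 23 °C
Reagents that add atoms: tert-butyldimethylsilyl chloride, CC(C)(C)[Si](C)(C)Cl
Why: Exhaustive silylation followed by selective hydrolysis of the far more labile silyl ester is the routine silyl protection of the phenol of a hydroxybenzoic acid.

Step 14
Reactants: 26 diol; 29 protected acid
Product: 30 (1R,4R,5S,6S)-4-hydroxy-9-methoxydauca-8(14),9-dien-6-yl 4-(tert-butyldimethylsilyloxy)benzoate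
Conditions: DCC (1.5 equiv), DMAP (0.5 equiv), CH2Cl2, 23 °C
Reagents that add atoms: none
Why: Steglich esterification acylates only the secondary C6 hydroxyl, the tertiary C4 hydroxyl being inert, and the mildly basic medium preserves the methoxydiene.

Step 15
Reactants: 30 methoxydiene ester
Product: 31 (1R,4R,5S,6S)-4-hydroxy-9-oxodauc-8(14)-en-6-yl 4-(tert-butyldimethylsilyloxy)benzoate
Conditions: oxalic acid (0.2 equiv), THF/H2O 4:1, 0 °C
Reagents that add atoms: water, O
Why: Mild enol ether hydrolysis of the 2-methoxy-1,3-diene proceeds by protonation at C10, the carbon β to the methoxy oxygen, and loss of methanol to give the α-methylene ketone, while the C4 carbinol, no longer allylic to an enol ether or β to a ketone, is stable.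

Step 16
Reactants: 31 α-methylene ketone
Product: 32 (1R,4R,5S,6S,9R)-4,9-dihydroxydauc-8(14)-en-6-yl 4-(tert-butyldimethylsilyloxy)benzoate
Conditions: NaBH4, CeCl3·7H2O, MeOH, −78 °C
Reagents that add atoms: none
Why: Luche reduction gives 1,2-addition to the enone without touching the ester, and the axial C15 methyl group, 1,3 to C9, shields the β face, so hydride should enter from the α face and give the 9β-alcohol (9R).

Step 17
Reactants: 32 9β-alcohol
Product: 33 (1R,4R,5S,6S,9S)-4-hydroxy-9-(4-nitrobenzoyloxy)dauc-8(14)-en-6-yl 4-(tert-butyldimethylsilyloxy)benzoate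
Conditions: PPh3, DIAD, 4-nitrobenzoic acid (3 equiv each), toluene, 0 to 23 °C
Reagents that add atoms: 4-nitrobenzoic acid, O=C(O)c1ccc(cc1)[N+](=O)[O-]
Why: In this Mitsunobu inversion the pseudo-axial 9β-oxyphosphonium group is displaced by the carboxylate from the open α face in an SN2 process, which sets C9 as S, and the tertiary C4 hydroxyl does not react.

Step 18
Reactants: 33 diester
Product: 34 ferugin
Conditions: K2CO3 (2 equiv), MeOH, 0 °C; aq NH4Cl
Reagents that add atoms: none
Why: Base-mediated methanolysis removes the activated, unhindered 4-nitrobenzoate and the phenolic silyl ether, whereas the crowded C6 ester is further deactivated as soon as its phenol is ionised and should survive.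

Compound list
1 | 2,5-dimethoxytoluene | Cc1cc(OC)ccc1OC | starting material
2 | isobutyryl chloride | CC(C)C(=O)Cl | starting material
3 | 1-(2,5-dimethoxy-4-methylphenyl)-2-methylpropan-1-one | CC(C)C(=O)c1cc(OC)c(C)cc1OC | intermediate
4 | 1-(2-hydroxy-5-methoxy-4-methylphenyl)-2-methylpropan-1-one | CC(C)C(=O)c1cc(OC)c(C)cc1O | intermediate
5 | (3aS,7aS)-2-allyl-1,3-bis(4-bromobenzyl)-2-chlorooctahydro-1H-benzo[d][1,3,2]diazasilole | C=CC[Si]1(Cl)N(Cc2ccc(Br)cc2)[C@H]2CCCC[C@@H]2N1Cc1ccc(Br)cc1 | starting material
6 | aryloxysilane (5 with chloride replaced by the phenolic oxygen of 4) | C=CC[Si]1(Oc2cc(C)c(OC)cc2C(=O)C(C)C)N(Cc2ccc(Br)cc2)[C@H]2CCCC[C@@H]2N1Cc1ccc(Br)cc1 | intermediate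
7 | spirocyclic allyl-transfer adduct (Si bound to O4, O6 and both nitrogens; C4 R) | C=CC[C@]1(C(C)C)O[Si]2(Oc3cc(C)c(OC)cc31)N(Cc1ccc(Br)cc1)[C@H]1CCCC[C@@H]1N2Cc1ccc(Br)cc1 | intermediate
8 | (R)-2-(3-hydroxy-2-methylhex-5-en-3-yl)-4-methoxy-5-methylphenol | C=CC[C@@](O)(C(C)C)c1cc(OC)c(C)cc1O | intermediate
9 | (4R)-4-allyl-2,2-di-tert-butyl-4-isopropyl-6-methoxy-7-methyl-4H-benzo[d][1,3,2]dioxasiline | C=CC[C@]1(C(C)C)O[Si](C(C)(C)C)(C(C)(C)C)Oc2cc(C)c(OC)cc21 | intermediate
10 | 3-[(4R)-2,2-di-tert-butyl-4-isopropyl-6-methoxy-7-methyl-4H-benzo[d][1,3,2]dioxasilin-4-yl]propane-1,2-diol (both epimers at the secondary carbinol) | OCC(O)C[C@]1(C(C)C)O[Si](C(C)(C)C)(C(C)(C)C)Oc2cc(C)c(OC)cc21 | intermediate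
11 | 2-[(4R)-2,2-di-tert-butyl-4-isopropyl-6-methoxy-7-methyl-4H-benzo[d][1,3,2]dioxasilin-4-yl]acetaldehyde | O=CC[C@]1(C(C)C)O[Si](C(C)(C)C)(C(C)(C)C)Oc2cc(C)c(OC)cc21 | intermediate
12 | 2-[(4R)-2,2-di-tert-butyl-4-isopropyl-6-methoxy-7-methyl-4H-benzo[d][1,3,2]dioxasilin-4-yl]acetic acid | OC(=O)C[C@]1(C(C)C)O[Si](C(C)(C)C)(C(C)(C)C)Oc2cc(C)c(OC)cc21 | intermediate
13 | N-ethyl-N-nitrosourea | CCN(N=O)C(N)=O | starting material
14 | acid chloride of 12 | ClC(=O)C[C@]1(C(C)C)O[Si](C(C)(C)C)(C(C)(C)C)Oc2cc(C)c(OC)cc21 | intermediate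
15 | diazoethane | CC=[N+]=[N-] | intermediate
16 | 3-diazo-1-[(4R)-2,2-di-tert-butyl-4-isopropyl-6-methoxy-7-methyl-4H-benzo[d][1,3,2]dioxasilin-4-yl]butan-2-one | CC(=[N+]=[N-])C(=O)C[C@]1(C(C)C)O[Si](C(C)(C)C)(C(C)(C)C)Oc2cc(C)c(OC)cc21 | intermediate
17 | norcaradiene valence isomer of 18 (cyclopropane C1–C5–C10, C15 over the C6=C7–C8=C9 diene, C2 and C4 cis on the cyclopropane, C4 R) | C[C@@]12C(=O)C[C@]3(C(C)C)O[Si](C(C)(C)C)(C(C)(C)C)OC4=CC(C)=C(OC)[C@H]1[C@]243 | intermediate
18 | (1R,4R)-4,6-(di-tert-butylsilanediyldioxy)-9-methoxydauca-5,7,9-trien-2-one | CC1=CC2=C3[C@](C)(C(=O)C[C@]3(C(C)C)O[Si](C(C)(C)C)(C(C)(C)C)O2)C=C1OC | intermediate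
19 | (1R,2S,4R)-4,6-(di-tert-butylsilanediyldioxy)-9-methoxydauca-5,7,9-trien-2-ol (2α-OH) | CC1=CC2=C3[C@](C)([C@@H](O)C[C@]3(C(C)C)O[Si](C(C)(C)C)(C(C)(C)C)O2)C=C1OC | intermediate
20 | O-[(1R,2S,4R)-4,6-(di-tert-butylsilanediyldioxy)-9-methoxydauca-5,7,9-trien-2-yl] 1H-imidazole-1-carbothioate | CC1=CC2=C3[C@](C)([C@@H](OC(=S)n4ccnc4)C[C@]3(C(C)C)O[Si](C(C)(C)C)(C(C)(C)C)O2)C=C1OC | intermediate
21 | (1R,4R)-4,6-(di-tert-butylsilanediyldioxy)-9-methoxydauca-5,7,9-triene | CC1=CC2=C3[C@](C)(CC[C@]3(C(C)C)O[Si](C(C)(C)C)(C(C)(C)C)O2)C=C1OC | intermediate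
22 | (1R,4R)-9-methoxydauca-5,7,9-triene-4,6-diol (trienol) | CC1=CC(O)=C2[C@](C)(CC[C@@]2(O)C(C)C)C=C1OC | intermediate
23 | (1R,4R,5R)-4-hydroxy-9-methoxydauca-7,9-dien-6-one (4β-OH, 5αH, trans-fused) | CC1=CC(=O)[C@@H]2[C@](C)(CC[C@@]2(O)C(C)C)C=C1OC | intermediate
24 | dilithium salt: C4 alkoxide and C6=C7, C8=C14 extended enolate of 23 | [Li+].[Li+].C=C1C=C([O-])[C@@H]2[C@](C)(CC[C@@]2([O-])C(C)C)C=C1OC | intermediate
25 | (1R,4R,5R)-4-hydroxy-9-methoxydauca-8(14),9-dien-6-one | C=C1CC(=O)[C@@H]2[C@](C)(CC[C@@]2(O)C(C)C)C=C1OC | intermediate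
26 | (1R,4R,5S,6S)-9-methoxydauca-8(14),9-diene-4,6-diol (4β-OH, 6α-OH) | C=C1C[C@H](O)[C@@H]2[C@](C)(CC[C@@]2(O)C(C)C)C=C1OC | intermediate
27 | 4-hydroxybenzoic acid | O=C(O)c1ccc(O)cc1 | starting material
28 | tert-butyldimethylsilyl 4-(tert-butyldimethylsilyloxy)benzoate | CC(C)(C)[Si](C)(C)Oc1ccc(C(=O)O[Si](C)(C)C(C)(C)C)cc1 | intermediate
29 | 4-(tert-butyldimethylsilyloxy)benzoic acid | CC(C)(C)[Si](C)(C)Oc1ccc(C(=O)O)cc1 | intermediate
30 | (1R,4R,5S,6S)-4-hydroxy-9-methoxydauca-8(14),9-dien-6-yl 4-(tert-butyldimethylsilyloxy)benzoate | C=C1C[C@H](OC(=O)c3ccc(O[Si](C)(C)C(C)(C)C)cc3)[C@@H]2[C@](C)(CC[C@@]2(O)C(C)C)C=C1OC | intermediate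
31 | (1R,4R,5S,6S)-4-hydroxy-9-oxodauc-8(14)-en-6-yl 4-(tert-butyldimethylsilyloxy)benzoate | C=C1C[C@H](OC(=O)c3ccc(O[Si](C)(C)C(C)(C)C)cc3)[C@@H]2[C@](C)(CC[C@@]2(O)C(C)C)CC1=O | intermediate
32 | (1R,4R,5S,6S,9R)-4,9-dihydroxydauc-8(14)-en-6-yl 4-(tert-butyldimethylsilyloxy)benzoate (9β-OH) | C=C1C[C@H](OC(=O)c3ccc(O[Si](C)(C)C(C)(C)C)cc3)[C@@H]2[C@](C)(CC[C@@]2(O)C(C)C)C[C@H]1O | intermediate
33 | (1R,4R,5S,6S,9S)-4-hydroxy-9-(4-nitrobenzoyloxy)dauc-8(14)-en-6-yl 4-(tert-butyldimethylsilyloxy)benzoate | C=C1C[C@H](OC(=O)c3ccc(O[Si](C)(C)C(C)(C)C)cc3)[C@@H]2[C@](C)(CC[C@@]2(O)C(C)C)C[C@@H]1OC(=O)c1ccc(cc1)[N+](=O)[O-] | intermediate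
34 | ferugin, (1R,4R,5S,6S,9S)-4,9-dihydroxydauc-8(14)-en-6-yl 4-hydroxybenzoate | C=C1C[C@H](OC(=O)c2ccc(O)cc2)[C@@H]2[C@](C)(CC[C@@]2(O)C(C)C)C[C@@H]1O | target

Total step count: 18. Longest linear sequence: 17 (steps 1–12 and 14–18).

Steps most likely to fail

Step 12. The amide base may remove C5–H instead of a C14 hydrogen, which would be followed by loss of O4 or retro-aldol opening of the five-membered ring. The enolate may also be protonated at C14, or the β,γ-unsaturated ketone may reconjugate before it is reduced. The fallback gives up enolate deconjugation. It sets out from 23 and comes back at 31. The conjugated dienone 23 is reduced first with Me4NBH(OAc)3 in MeCN/AcOH to the 6α-allylic alcohol F1. This is esterified with 29 (DCC, DMAP) to the dienyl ester F2. Oxalic acid in aqueous THF then gives the endocyclic 2-methyl enone F3. Conjugate reduction with LiBH(sBu)3 at −78 °C and trapping of the C8 enolate with PhSeBr from the α face give the α-phenylselanyl ketone F4. Oxidation with H2O2 triggers selenoxide syn-elimination. This should turn towards C14, because the C7 hydrogens sit next to the acyloxy carbon and are outnumbered, and it delivers 31.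

Step 7. A 1,2-hydride shift from C15, insertion into the isopropyl methine C–H or electrophilic substitution at C10 may outrun the cyclopropanation. The fallback separates ring construction from formation of the quaternary centre. It sets out from 12 by way of its chloride 14 and comes back at 18. Chloride 14 is treated with ethereal CH2N2 to give the terminal diazo ketone F5, the substrate class with the widest Buchner record and with no hydrogen next to the carbenoid carbon. Rh2(OAc)4 in CH2Cl2 converts it, under the same tether control, into the C1-unsubstituted azulenone F6. The doubly allylic C1–H is then removed with KN(SiMe3)2 at −78 °C, and the enolate is methylated with MeI on the β face, opposite to the isopropyl group, which gives 18.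

Step 17 (fed by step 16). Poor facial selectivity in the hydride addition, attack of the carboxylate at C14 with allylic shift, or elimination of the activated allylic alcohol may erode the C9 configuration. The fallback replaces substrate control plus inversion by reagent control. It sets out from 31 and comes back at 34. Corey–Bakshi–Shibata reduction of 31 uses (R)-2-methyl-CBS-oxazaborolidine and BH3·SMe2 at −40 °C, with the alkenyl side acting as the large group. It gives the 9S alcohol O-silyl ferugin F7 directly, and Bu4NF/AcOH in THF removes the phenolic silyl ether to give 34.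

Further compounds
F1 | step 12 | (1R,4R,5S,6S)-9-methoxydauca-7,9-diene-4,6-diol | CC1=C[C@H](O)[C@@H]2[C@](C)(CC[C@@]2(O)C(C)C)C=C1OC
F2 | step 12 | (1R,4R,5S,6S)-4-hydroxy-9-methoxydauca-7,9-dien-6-yl 4-(tert-butyldimethylsilyloxy)benzoate | CC1=C[C@H](OC(=O)c3ccc(O[Si](C)(C)C(C)(C)C)cc3)[C@@H]2[C@](C)(CC[C@@]2(O)C(C)C)C=C1OC
F3 | step 12 | (1R,4R,5S,6S)-4-hydroxy-9-oxodauc-7-en-6-yl 4-(tert-butyldimethylsilyloxy)benzoate | CC1=C[C@H](OC(=O)c3ccc(O[Si](C)(C)C(C)(C)C)cc3)[C@@H]2[C@](C)(CC[C@@]2(O)C(C)C)CC1=O
F4 | step 12 | (1R,4R,5S,6S,8R)-4-hydroxy-9-oxo-8-(phenylselanyl)daucan-6-yl 4-(tert-butyldimethylsilyloxy)benzoate | C[C@@]1([Se]c4ccccc4)C[C@H](OC(=O)c3ccc(O[Si](C)(C)C(C)(C)C)cc3)[C@@H]2[C@](C)(CC[C@@]2(O)C(C)C)CC1=O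
F5 | step 7 | 1-diazo-3-[(4R)-2,2-di-tert-butyl-4-isopropyl-6-methoxy-7-methyl-4H-benzo[d][1,3,2]dioxasilin-4-yl]propan-2-one | [N-]=[N+]=CC(=O)C[C@]1(C(C)C)O[Si](C(C)(C)C)(C(C)(C)C)Oc2cc(C)c(OC)cc21
F6 | step 7 | (1R,4R)-4,6-(di-tert-butylsilanediyldioxy)-9-methoxy-15-nordauca-5,7,9-trien-2-one | CC1=CC2=C3[C@H](C(=O)C[C@]3(C(C)C)O[Si](C(C)(C)C)(C(C)(C)C)O2)C=C1OC
F7 | step 17 | (1R,4R,5S,6S,9S)-4,9-dihydroxydauc-8(14)-en-6-yl 4-(tert-butyldimethylsilyloxy)benzoate | C=C1C[C@H](OC(=O)c3ccc(O[Si](C)(C)C(C)(C)C)cc3)[C@@H]2[C@](C)(CC[C@@]2(O)C(C)C)C[C@@H]1O
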